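Remarks on the chemistry (assumptions)
- Germacrane numbering, defined in the first section, is used for all later compounds; lactones 26–29 are named as 2,3-secogermacranes because their C2–C3 bond does not yet exist.
- Compound 26 is expected as a mixture of C6 epimers, and 34 and 35 as mixtures of C8 epimers; these centres are removed in steps 15 and 20.
- Metal-bound intermediates 25, 30 and 31 are drawn without ancillary ligands (chloride, TMEDA, solvent).

## Structural features

The target is a germacrane sesquiterpenoid with the carbocycle C1H2–C2H=C3–C4(CH3)(OH)–C5H2–C6H(OAc)–C7–C8=C9H–C10(CH3)–C1, an ether oxygen between C3 and C10, and a butenolide C7=C11(C13H2OAc)–C12(=O)–O–C8. The ether bridge makes C1–C2–C3–O–C10 a 2,3-dihydrofuran whose enol ether carbon C3 is a bridgehead of an 11-oxabicyclo[6.2.1] frame, and the γ-ylidene butenolide shares the C7–C8 bond, so that C11=C7–C8=C9 is a dienyl enol ester. There are three stereocentres: C4 (S, tertiary alcohol) and C6 (S, secondary acetate), which are 1,3-anti across C5, and C10 (S, quaternary, ether oxygen). C10 is separated from the other two by C8=C9 on one side and C1–C2=C3 on the other and must be set independently. C2=C3 is trans within the ten-membered ring (forced by the five-membered ring), and C8=C9 has C7 and C10 cis (8E by CIP). The fragile groups are the bridgehead enol ether (acid; also ketalisation by the transannular C4 hydroxyl), the enol lactone with its cross-conjugated diene (base, nucleophiles, oxidants), the tertiary C10–O bond next to C8=C9, and the two acetates. The real difficulty is the bridged enol ether at C3, which is flanked by two fully substituted oxygen-bearing carbons (C4 and C10), together with the late appearance of the ylidene butenolide. The key step uses the fact that C2=C3–O–C10 is at the oxidation level of an ester C3(=O)–O–C10. Cutting C2=C3 collapses the dihydrofuran and the carbocycle to a nine-membered lactone (O, C3, C4, C5, C6, C7, C8, C9, C10) with an allyl group on C10, the butenolide being carried as a furan (C7, C8, O, C12, C11).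

## Logic of the disconnections

38 ⇒ 37 ⇒ 36. The acetyl C–O bonds at O6 and O13 are cut, and one stage earlier the three O–Si bonds. Esters cannot pass through the titanium reagent of the key step, so all hydroxyls travel as silyl ethers and the acetates come last. The gain is uniform protection. The forward steps must remove three silyl groups without hydrating C2=C3 or opening the enol lactone, and must acetylate the primary and secondary hydroxyls while leaving the tertiary C4 hydroxyl free.

36 ⇒ 34 ⇒ 32. The C8=C9 π bond is cut (adding water back at C8), then the C12=O and C8–OH oxygens are removed to return to an aromatic furan. A butenolide carbonyl would compete with the lactone carbonyl for the titanium alkylidene, whereas a furan is inert. The gain is that the sensitive dienyl enol ester appears only three steps from the end. The demand is an oxidant that takes the furan in preference to the enol ether; regiochemistry is fixed because C12 carries the only furan α-hydrogen, and the ring allows only the cis C7/C10 olefin.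

32 ⇒ 29. The C2=C3 bond is cut, returning a carbonyl oxygen to C3 and a terminal CH2 to C2. This is the strategic simplification: the bridged bicycle with its bridgehead enol ether becomes a nine-membered lactone carrying an allyl group, with C4, C6 and C10 already in place. The forward step needs a titanium alkylidene to form at the only alkene and to add to a carbonyl shielded by two quaternary carbons, with no other carbonyl present.

29 ⇒ 28 ⇒ 27 ⇒ 26 ⇒ 24. The C6–C7 bond is cut. The ester of a tertiary alcohol cannot reasonably be made by lactonisation, so the ring is closed at C6–C7 with the ester already present. An arylchromium reagent is chosen because it adds to aldehydes but not to esters; a more polar aryl metal at C7 would attack C3 through a six-membered transition state. The configuration of C6 from the ring closure is not relied upon: it is erased by oxidation and set by a reagent-controlled reduction. The demands are a medium-ring closure at high dilution and oxidative addition at a doubly flanked furyl iodide.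

24 ⇒ 23 ⇒ 14 + 21. The ester C3–O(C10) bond is cut, dividing the molecule into a C10 carbinol and a C3–C6 acid. C6 is carried as a Weinreb amide, which becomes the aldehyde in one step without touching the hindered ester. The demand is acylation of a tertiary alkoxide by an acyl fluoride with a fully substituted α-carbon.

21 ⇒ 20 ⇒ 18 ⇒ 17 ⇒ 16 ⇒ 15. Only functional-group bonds are cut. C4 with its methyl and oxygen is taken from the chiral pool, and the two carboxyls are told apart by tying the α-hydroxy acid into a dioxolanone. The demand is that the tertiary centre is never broken, which holds because no step touches a bond to C4.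

14 ⇒ 12 ⇒ 11 ⇒ 5 + 8. The C7–I bond, the C1–C2 bond (vinyl to CH2) and the C8–C9 bond (furyl to CH2) are cut. Both C–C bonds are made by opening epoxides at CH2 carbons next to C10, so the quaternary centre is carried unchanged from an epoxide. The demands are ortho-lithiation next to bromine and a halogen exchange that tolerates the allyl group.

8 ⇒ 6 and 5 ⇒ 4 ⇒ 1. The epoxide C–O bonds are cut back to the alkene, giving C10 by a catalytic asymmetric epoxidation. The C11–C13 bond is cut back to a symmetrical dibromide, where mono-exchange needs no regiocontrol.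

## Other disconnections considered

Alternative 1: The cut is C5–C6 and C4–O, with an isoxazoline as a masked β-hydroxy ketone. In the forward step aldoxime A2 (C6 aldoxime on the butenolide, isopropenyl group C4(CH3)=C5H2 on C3 of the dihydrofuran) would be converted with NaOCl into a nitrile oxide. This would add to the 1,1-disubstituted alkene with oxygen going to C4, giving isoxazoline A1 and closing the ten-membered ring.
- In its favour: C4–O and the C6 carbonyl are installed in one step. After N–O cleavage (Mo(CO)6), the C4 hydroxyl could direct an anti-selective reduction (Me4NBH(OAc)3) that matches the 1,3-anti C4/C6 relation of 38. This internal control of C6 would be better than the external catalyst control of step 16.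
- It needs no silyl groups, carries the C13 acetate from the start, and needs about three steps after the key step. On protecting-group economy and on step count after the key step it is the better plan. It is the equal of the chosen plan in closing the carbocycle and a five-membered heterocycle in one operation.
- Against it: C4 would be created in the key step on a freely rotating isopropenyl group, with only the remote C10 to bias the face. The dipolarophile is the terminus of a 2-alkoxydiene and NaOCl is an electrophilic chlorinating oxidant. The nitrile oxide is conjugated to the butenolide and can dimerise if ring closure is slow, and ten-membered closures lie between the two regiochemical modes.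
- The whole dienyl enol lactone and the enol ether must exist before the key step and survive the N–O reduction. By contrast, 29 and 32 carry only a furan and silyl ethers through step 18, and step 18 creates no stereocentre.

Alternative 2: The cut is C9–C10 plus a sacrificial C3–C8 bond. In the forward step furan enone A4 (a 2-methyl-5-alkylfuran with C4 and C6 in the tether and a dienophile C9H2=C8(OAc)–C7(=O)) would undergo an intramolecular Diels–Alder reaction (Me2AlCl or heat) to oxanorbornene A3. This forms C10 with its methyl group and the C3–O–C10 bridge in one step.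
- Correction: A3 must carry the (6S) silyl ether. A drawing with (6R) would lead to the C6 epimer of 38 or require an extra inversion, so A3 is written here as the (6S) compound.
- In its favour: the quaternary C10–O centre and the ether bridge arrive together in a concerted cycloaddition from a simple furan. On directness of making the bridge it is the equal of the chosen plan, and it needs no asymmetric epoxidation, which is a point in its favour. Two rings are closed, as in step 18.
- Against it: the configuration of C10 is relayed from C4 and C6 through a flexible tether, and furan Diels–Alder adducts revert easily. A3 contains neither C11–C13 nor the ten-membered ring.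
- The C3–C8 bond must later break so that C3 becomes an enol ether carbon. This needs either a heterolysis that puts negative charge on an α-oxygenated allylic carbon, or an alkoxy-radical β-scission followed by transposition of C1=C2 to C2=C3, and then a butenolide annulation on C7/C8.
- That is at least eight steps after the key step, with the enol ether present throughout. The chosen plan puts its mechanistic risk into one step and reaches 38 four steps later.

Alternative 3: The cut is C1–C10 (formed) with C3–C8 (broken). In the forward step the potassium alkoxide (KH, 18-crown-6) of cyclohexanol A6 (C3 vinyl carbinol and C8 (E)-2-silyloxypropenyl group cis on a cyclohexane fused to the butenolide) would undergo a [3,3] shift to the ten-membered ketone A5.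
- In its favour: the anionic oxy-Cope ring expansion is an established way to cyclodecenones and makes a C–C bond of the carbocycle. With C7 axial in a chair transition structure, which the cis isomer can reach, it would give C8=C9 with C7 and C10 cis, as required.
- The butenolide is already present, so no late oxidation next to an enol ether is needed. On this point it is better than the chosen plan.
- The dihydrofuran would then come from desilylation at C10 and cyclodehydration onto the C3 ketone, which can only eliminate towards C2. This is as simple as step 18.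
- Against it: the configuration of C10 depends on the enol ether geometry and on chair versus boat. A6 has three contiguous fully substituted carbons (C3, C4, C8). C8 is doubly allylic and carries the lactone oxygen next to the C3 alkoxide, so epoxide formation by loss of carboxylate or ionisation would compete.
- KH could also deprotonate C6 vinylogously and expel silanolate, the MOM group needs acid that the enol ether will not tolerate, and A6 would take many steps to make. The chosen plan instead fixes C4 and C10 from the chiral pool and an asymmetric epoxidation before any ring is closed.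

Key step: step 18

## Route

Step 1
Reactants: 1 3,4-dibromofuran
Product: 4 (4-bromofuran-3-yl)methanol, via 3-bromo-4-lithiofuran 2 (not isolated), via 4-bromofuran-3-carbaldehyde 3 (not isolated)
Conditions: n-BuLi (1.0 equiv), Et2O, −78 °C; DMF, −78 → 0 °C; then MeOH, NaBH4, 0 °C
Reagents that add atoms: N,N-dimethylformamide, CN(C)C=O
Why: Mono bromine–lithium exchange of the symmetrical dibromide needs no regiocontrol, and formylation with DMF followed by borohydride reduction in the same flask installs C13; the temperature is kept low because 3-lithiofurans ring-open on warming.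

Step 2
Reactants: 4 (4-bromofuran-3-yl)methanol
Product: 5 [(4-bromofuran-3-yl)methoxy](tert-butyl)dimethylsilane
Conditions: TBSCl, imidazole, DMF, 0 °C → rt
Reagents that add atoms: tert-butyldimethylsilyl chloride, CC(C)(C)[Si](C)(C)Cl
Why: Standard silylation of a primary alcohol; the TBS ether is a poor directing group, which matters for the lithiation in step 4.

Step 3
Reactants: 6 2-methylprop-2-en-1-ol
Product: 8 [(2R)-2-methyloxiran-2-yl]methyl 4-methylbenzenesulfonate, via (S)-2-methylglycidol 7 (not isolated)
Conditions: Ti(OiPr)4 (5 mol%), L-(+)-diethyl tartrate (6 mol%), cumene hydroperoxide, 4 Å molecular sieves, CH2Cl2, −20 °C; P(OMe)3; then Et3N, DMAP (cat.), TsCl, −10 °C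
Reagents that add atoms: cumene hydroperoxide, CC(C)(OO)c1ccccc1; 4-toluenesulfonyl chloride, Cc1ccc(cc1)S(Cl)(=O)=O
Why: Sharpless asymmetric epoxidation with L-(+)-tartrate delivers oxygen to the face that gives (S)-7 (the same sense as allyl alcohol to (S)-glycidol), and in situ tosylation avoids isolating the water-soluble epoxy alcohol. The descriptor changes to R only because CH2OTs outranks the ring CH2; this quaternary carbon becomes C10.

Step 4
Reactants: 5 [(4-bromofuran-3-yl)methoxy](tert-butyl)dimethylsilane; 8 [(2R)-2-methyloxiran-2-yl]methyl 4-methylbenzenesulfonate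
Product: 11 (2R)-2-({3-bromo-4-[(tert-butyldimethylsilyloxy)methyl]furan-2-yl}methyl)-2-methyloxirane, via furyllithium 9 (not isolated), via hydroxy tosylate 10 (not isolated)
Conditions: LiN(iPr)2, THF, −78 °C; 8, BF3·OEt2, −78 °C; aqueous work-up, then K2CO3, MeOH, rt
Reagents that add atoms: none
Why: Deprotonation occurs at the furan α-position next to bromine (more acidic than the other α-position), and BF3-assisted SN2 opening of the epoxide at its CH2 forms C8–C9. Base then closes a new epoxide by displacement of tosylate; no bond to the quaternary carbon is broken, so its configuration is carried over.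

Step 5
Reactants: 11 (2R)-2-({3-bromo-4-[(tert-butyldimethylsilyloxy)methyl]furan-2-yl}methyl)-2-methyloxirane
Product: 12 (2S)-1-{3-bromo-4-[(tert-butyldimethylsilyloxy)methyl]furan-2-yl}-2-methylpent-4-en-2-ol
Conditions: CH2=CHMgBr, CuI (10 mol%), THF, −30 → 0 °C
Reagents that add atoms: vinylmagnesium bromide, C=C[Mg]Br
Why: Copper-catalysed Grignard opening of a 2,2-disubstituted epoxide occurs at the CH2 carbon and gives the C10 carbinol with its allyl group; the furyl bromide does not couple at this temperature.

Step 6
Reactants: 12 (2S)-1-{3-bromo-4-[(tert-butyldimethylsilyloxy)methyl]furan-2-yl}-2-methylpent-4-en-2-ol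
Product: 14 (2S)-1-{4-[(tert-butyldimethylsilyloxy)methyl]-3-iodofuran-2-yl}-2-methylpent-4-en-2-ol, via dilithio species 13 (not isolated)
Conditions: MeLi (1.05 equiv), Et2O, −78 °C; t-BuLi (2.1 equiv), −78 °C; I2, THF, −78 °C
Reagents that add atoms: iodine, II
Why: After deprotonation of the hydroxyl, bromine–lithium exchange and iodination give the furyl iodide needed for oxidative addition in step 14. The sequence is kept cold and short so that the 3-furyllithium neither ring-opens nor takes the silyl group from the neighbouring CH2O.

Step 7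
Reactants: 15 (S)-citramalic acid [(2S)-2-hydroxy-2-methylbutanedioic acid]
Product: 16 2-[(4S)-2,2,4-trimethyl-5-oxo-1,3-dioxolan-4-yl]acetic acid
Conditions: Me2C(OMe)2, TsOH·H2O (cat.), acetone, rt
Reagents that add atoms: 2,2-dimethoxypropane, COC(C)(C)OC
Why: Acetalisation ties the α-hydroxy acid into a five-membered dioxolanone and leaves the other carboxyl free, which differentiates the future C3 and C6; the stereocentre (future C4) is not touched.

Step 8
Reactants: 16 2-[(4S)-2,2,4-trimethyl-5-oxo-1,3-dioxolan-4-yl]acetic acid
Product: 17 N-methoxy-N-methyl-2-[(4S)-2,2,4-trimethyl-5-oxo-1,3-dioxolan-4-yl]acetamide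
Conditions: MeNHOMe·HCl, EDC·HCl, N-methylmorpholine, CH2Cl2, 0 °C → rt
Reagents that add atoms: N,O-dimethylhydroxylamine hydrochloride, CNOC.Cl
Why: Carbodiimide amide coupling of the free carboxyl gives a Weinreb amide as the latent C6 aldehyde.

Step 9
Reactants: 17 N-methoxy-N-methyl-2-[(4S)-2,2,4-trimethyl-5-oxo-1,3-dioxolan-4-yl]acetamide
Product: 18 (2S)-2-hydroxy-4-[methoxy(methyl)amino]-2-methyl-4-oxobutanoic acid
Conditions: LiOH, THF–H2O, 0 °C → rt; then HCl (aq.) to pH 2
Reagents that add atoms: lithium hydroxide, [Li+].[OH-]
Why: Saponification of the acetal ester releases acetone and the α-hydroxy acid; the amide is much less electrophilic and should survive.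

Step 10
Reactants: 18 (2S)-2-hydroxy-4-[methoxy(methyl)amino]-2-methyl-4-oxobutanoic acid
Product: 20 (2S)-4-[methoxy(methyl)amino]-2-methyl-4-oxo-2-(triethylsilyloxy)butanoic acid, via bis(triethylsilyl) derivative 19 (not isolated)
Conditions: TESOTf (2.3 equiv), 2,6-lutidine, CH2Cl2, −78 → 0 °C; then K2CO3, MeOH–H2O, 0 °C
Reagents that add atoms: triethylsilyl trifluoromethanesulfonate, CC[Si](CC)(CC)OS(=O)(=O)C(F)(F)F
Why: The silyl triflate silylates the tertiary hydroxyl and the carboxyl, and mild base then cleaves only the labile silyl ester. TES is the smallest silyl group robust enough for the route, which keeps C3 as accessible as possible for steps 12 and 18.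

Step 11
Reactants: 20 (2S)-4-[methoxy(methyl)amino]-2-methyl-4-oxo-2-(triethylsilyloxy)butanoic acid
Product: 21 (2S)-4-[methoxy(methyl)amino]-2-methyl-4-oxo-2-(triethylsilyloxy)butanoyl fluoride
Conditions: cyanuric fluoride, pyridine, CH2Cl2, −10 °C
Reagents that add atoms: cyanuric fluoride, Fc1nc(F)nc(F)n1
Why: Carboxylic acids are converted into acyl fluorides by cyanuric fluoride under conditions that spare silyl ethers; the acyl fluoride has a small leaving group and no α-hydrogen, so neither ketene formation nor epimerisation is possible.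

Step 12
Reactants: 14 (2S)-1-{4-[(tert-butyldimethylsilyloxy)methyl]-3-iodofuran-2-yl}-2-methylpent-4-en-2-ol; 21 (2S)-4-[methoxy(methyl)amino]-2-methyl-4-oxo-2-(triethylsilyloxy)butanoyl fluoride
Product: 23 (2S)-1-{4-[(tert-butyldimethylsilyloxy)methyl]-3-iodofuran-2-yl}-2-methylpent-4-en-2-yl (2S)-4-[methoxy(methyl)amino]-2-methyl-4-oxo-2-(triethylsilyloxy)butanoate, via potassium alkoxide 22 (not isolated)
Conditions: KN(SiMe3)2 (1.0 equiv), THF, −78 °C; then 21, −78 → 0 °C
Reagents that add atoms: none
Why: A preformed tertiary alkoxide is acylated by the acyl fluoride, the combination of strongest nucleophile and smallest leaving group for a doubly hindered ester; one equivalent of base and low temperature are used so that deprotonation at C5 does not compete.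

Step 13
Reactants: 23 (2S)-1-{4-[(tert-butyldimethylsilyloxy)methyl]-3-iodofuran-2-yl}-2-methylpent-4-en-2-yl (2S)-4-[methoxy(methyl)amino]-2-methyl-4-oxo-2-(triethylsilyloxy)butanoate
Product: 24 (2S)-1-{4-[(tert-butyldimethylsilyloxy)methyl]-3-iodofuran-2-yl}-2-methylpent-4-en-2-yl (2S)-2-methyl-4-oxo-2-(triethylsilyloxy)butanoate
Conditions: iBu2AlH, THF, −78 °C; potassium sodium tartrate (aq.)
Reagents that add atoms: none
Why: Weinreb amide reduction stops at the chelated hemiaminal and gives the C6 aldehyde on work-up; the ester of a tertiary alcohol with a quaternary α-carbon should be inert at this temperature.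

Step 14
Reactants: 24 (2S)-1-{4-[(tert-butyldimethylsilyloxy)methyl]-3-iodofuran-2-yl}-2-methylpent-4-en-2-yl (2S)-2-methyl-4-oxo-2-(triethylsilyloxy)butanoate
Product: 26 (4S,10S)-13-(tert-butyldimethylsilyloxy)-8,12-epoxy-6-hydroxy-4-(triethylsilyloxy)-2,3-secogermacra-1,7,11-trien-3,10-olide as a mixture of C6 epimers, via arylchromium species 25 (not isolated)
Conditions: CrCl2 (10 equiv), NiCl2 (0.1 equiv), DMSO, rt, slow addition of 24 to 0.002 M
Reagents that add atoms: none
Why: Intramolecular Nozaki–Hiyama–Kishi reaction: the C–I bond adds oxidatively to zerovalent nickel, the aryl group is passed to trivalent chromium, and the arylchromium species adds to the aldehyde but not to the ester, closing the nine-membered lactone at C6–C7. The configuration at C6 is not controlled here and is reset in steps 15 and 16.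

Step 15
Reactants: 26 (4S,10S)-13-(tert-butyldimethylsilyloxy)-8,12-epoxy-6-hydroxy-4-(triethylsilyloxy)-2,3-secogermacra-1,7,11-trien-3,10-olide (C6 epimers)
Product: 27 (4S,10S)-13-(tert-butyldimethylsilyloxy)-8,12-epoxy-6-oxo-4-(triethylsilyloxy)-2,3-secogermacra-1,7,11-trien-3,10-olide
Conditions: Dess–Martin periodinane, NaHCO3, CH2Cl2, rt
Reagents that add atoms: none
Why: Buffered Dess–Martin oxidation converges both C6 epimers on one furyl ketone without acid or base that could eliminate the β-silyloxy group.

Step 16
Reactants: 27 (4S,10S)-13-(tert-butyldimethylsilyloxy)-8,12-epoxy-6-oxo-4-(triethylsilyloxy)-2,3-secogermacra-1,7,11-trien-3,10-olide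
Product: 28 (4S,6S,10S)-13-(tert-butyldimethylsilyloxy)-8,12-epoxy-6-hydroxy-4-(triethylsilyloxy)-2,3-secogermacra-1,7,11-trien-3,10-olide
Conditions: (R)-2-methyl-CBS-oxazaborolidine (1.0 equiv), catecholborane, toluene, −78 → −40 °C
Reagents that add atoms: none
Why: Corey–Bakshi–Shibata reduction with the furyl group as the large substituent and C5H2 as the small one; the (R)-catalyst should deliver hydride to give (6S), by analogy with aryl alkyl ketones. Catecholborane is used so that the allyl group is not hydroborated.

Step 17
Reactants: 28 (4S,6S,10S)-13-(tert-butyldimethylsilyloxy)-8,12-epoxy-6-hydroxy-4-(triethylsilyloxy)-2,3-secogermacra-1,7,11-trien-3,10-olide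
Product: 29 (4S,6S,10S)-6,13-bis(tert-butyldimethylsilyloxy)-8,12-epoxy-4-(triethylsilyloxy)-2,3-secogermacra-1,7,11-trien-3,10-olide
Conditions: TBSOTf, 2,6-lutidine, CH2Cl2, −78 → 0 °C
Reagents that add atoms: tert-butyldimethylsilyl trifluoromethanesulfonate, CC(C)(C)[Si](C)(C)OS(=O)(=O)C(F)(F)F
Why: Silylation of the hindered secondary furyl carbinol with the silyl triflate and a non-nucleophilic base removes the last free hydroxyl before the titanium step.

Step 18
Reactants: 29 (4S,6S,10S)-6,13-bis(tert-butyldimethylsilyloxy)-8,12-epoxy-4-(triethylsilyloxy)-2,3-secogermacra-1,7,11-trien-3,10-olide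
Product: 32 (4S,6S,10S)-6,13-bis(tert-butyldimethylsilyloxy)-3,10:8,12-diepoxy-4-(triethylsilyloxy)germacra-2,7,11-triene, via titanium alkylidene 30 (not isolated), via oxatitanacyclobutane 31 (not isolated)
Conditions: TiCl4, TMEDA, Zn, PbCl2 (cat.), CH3CHBr2, THF–CH2Cl2, 0 → 65 °C
Reagents that add atoms: none
Why: Proposed new method: the low-valent titanium ethylidene made from CH3CHBr2 should exchange with the monosubstituted alkene of 29 (propene leaves) to give alkylidene 30 at C2, which adds [2+2] to the lactone carbonyl C3 to give 31; cycloreversion with loss of a titanium oxo species then forms C2=C3. The closest known reaction type is the olefinic ester cyclisation of acyclic esters to six- and seven-membered cyclic enol ethers with this reagent, or ester methylenation with Cp2TiCH2ClAlMe2 followed by enol ether–olefin ring-closing metathesis; the new elements are a medium-ring lactone as the ester and a bridgehead enol ether as the product. The dihydrofuran (O, C3, C2, C1, C10) closes in a 5-exo-trig sense with respect to C3=O through a tether of only C1 and C10, so the high effective molarity should offset the shielding of C3 by the quaternary C4 and C10. The ten-membered carbocycle is closed by the same C2–C3 bond as a transannular event across the existing nine-membered lactone, so it costs no macrocyclisation entropy. The trans ring geometry of C2=C3 is dictated by the five-membered ring and is allowed because the bridgehead alkene sits in a bicyclo[6.2.1] frame. No stereocentre is formed, and C4 (quaternary), C6 and C10 have no hydrogen that the basic TMEDA medium could epimerise. The selectivity needed is for one carbonyl group and one alkene: the butenolide is still a furan, every hydroxyl is a silyl ether, and the allyl group is the only alkene open to alkylidene exchange.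

Step 19
Reactants: 32 (4S,6S,10S)-6,13-bis(tert-butyldimethylsilyloxy)-3,10:8,12-diepoxy-4-(triethylsilyloxy)germacra-2,7,11-triene
Product: 34 (4S,6S,10S)-6,13-bis(tert-butyldimethylsilyloxy)-3,10-epoxy-8-hydroxy-4-(triethylsilyloxy)germacra-2,7(11)-dien-12,8-olide as a mixture of C8 epimers, via furan endoperoxide 33 (not isolated)
Conditions: O2, hν (visible), rose bengal (cat.), iPr2NEt, CH2Cl2, −78 °C; then warm to rt
Reagents that add atoms: dioxygen, O=O
Why: Singlet oxygen adds [4+2] across C8 and C12 of the trisubstituted furan, and the hindered amine removes the only α-hydrogen (at C12) in a Kornblum–DeLaMare fragmentation, giving the C12 carbonyl and the C8 hemiketal. The electron-rich furan should react faster than the hindered bridgehead enol ether; low temperature and stopping at full conversion of 32 support this.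

Step 20
Reactants: 34 (4S,6S,10S)-6,13-bis(tert-butyldimethylsilyloxy)-3,10-epoxy-8-hydroxy-4-(triethylsilyloxy)germacra-2,7(11)-dien-12,8-olide (C8 epimers)
Product: 36 (4S,6S,8E,10S)-6,13-bis(tert-butyldimethylsilyloxy)-3,10-epoxy-4-(triethylsilyloxy)germacra-2,7(11),8-trien-12,8-olide, via pseudo-mesylate 35 (not isolated)
Conditions: MsCl, Et3N, CH2Cl2, −40 → 0 °C
Reagents that add atoms: none
Why: Sulfonylation of the hemiketal hydroxyl (the only free OH), ionisation to the acyloxocarbenium ion and loss of a C9 proton is the usual dehydration of a γ-hydroxybutenolide to a γ-ylidene butenolide. C7 has no hydrogen, so C9 is the only site, and the nine-membered ring through the C3–O–C10 bridge allows only the isomer with C7 and C10 cis.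

Step 21
Reactants: 36 (4S,6S,8E,10S)-6,13-bis(tert-butyldimethylsilyloxy)-3,10-epoxy-4-(triethylsilyloxy)germacra-2,7(11),8-trien-12,8-olide
Product: 37 (4S,6S,8E,10S)-3,10-epoxy-4,6,13-trihydroxygermacra-2,7(11),8-trien-12,8-olide
Conditions: Bu4NF, AcOH (1:1), THF, 0 °C → rt
Reagents that add atoms: none
Why: Fluoride buffered with acetic acid removes the three silyl groups near neutral pH, which avoids both acid hydration of C2=C3 and base attack on the enol lactone. The C6 hydroxyl is trans to C12 across C7=C11, so it cannot translactonise.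

Step 22
Reactants: 37 (4S,6S,8E,10S)-3,10-epoxy-4,6,13-trihydroxygermacra-2,7(11),8-trien-12,8-olide
Product: 38 (4S,6S,8E,10S)-6,13-diacetoxy-3,10-epoxy-4-hydroxygermacra-2,7(11),8-trien-12,8-olide (CNP0144020.1)
Conditions: Ac2O, pyridine, DMAP (cat.), CH2Cl2, 0 °C
Reagents that add atoms: acetic anhydride, CC(=O)OC(C)=O
Why: Acetylation of the primary and secondary hydroxyls is fast under these conditions, while the tertiary C4 hydroxyl next to a quaternary bridgehead should remain free.

## Compound list

1 | 3,4-dibromofuran | Brc1cocc1Br | starting material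
2 | 3-bromo-4-lithiofuran | [Li]c1cocc1Br | intermediate (not isolated)
3 | 4-bromofuran-3-carbaldehyde | O=Cc1cocc1Br | intermediate (not isolated)
4 | (4-bromofuran-3-yl)methanol | OCc1cocc1Br | intermediate
5 | [(4-bromofuran-3-yl)methoxy](tert-butyl)dimethylsilane | CC(C)(C)[Si](C)(C)OCc1cocc1Br | intermediate
6 | 2-methylprop-2-en-1-ol | CC(=C)CO | starting material
7 | (S)-(2-methyloxiran-2-yl)methanol, (S)-2-methylglycidol | OC[C@@]1(C)CO1 | intermediate (not isolated)
8 | [(2R)-2-methyloxiran-2-yl]methyl 4-methylbenzenesulfonate | Cc1ccc(cc1)S(=O)(=O)OC[C@@]1(C)CO1 | intermediate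
9 | {3-bromo-4-[(tert-butyldimethylsilyloxy)methyl]furan-2-yl}lithium | CC(C)(C)[Si](C)(C)OCc1coc([Li])c1Br | intermediate (not isolated)
10 | (2R)-3-{3-bromo-4-[(tert-butyldimethylsilyloxy)methyl]furan-2-yl}-2-hydroxy-2-methylpropyl 4-methylbenzenesulfonate | Cc1ccc(cc1)S(=O)(=O)OC[C@](C)(O)Cc1occ(CO[Si](C)(C)C(C)(C)C)c1Br | intermediate (not isolated)
11 | (2R)-2-({3-bromo-4-[(tert-butyldimethylsilyloxy)methyl]furan-2-yl}methyl)-2-methyloxirane | CC(C)(C)[Si](C)(C)OCc1coc(C[C@]2(C)CO2)c1Br | intermediate
12 | (2S)-1-{3-bromo-4-[(tert-butyldimethylsilyloxy)methyl]furan-2-yl}-2-methylpent-4-en-2-ol | CC(C)(C)[Si](C)(C)OCc1coc(C[C@@](C)(O)CC=C)c1Br | intermediate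
13 | dilithio species of 12 (lithium alkoxide, 3-furyllithium) | CC(C)(C)[Si](C)(C)OCc1coc(C[C@@](C)(O[Li])CC=C)c1[Li] | intermediate (not isolated)
14 | (2S)-1-{4-[(tert-butyldimethylsilyloxy)methyl]-3-iodofuran-2-yl}-2-methylpent-4-en-2-ol | CC(C)(C)[Si](C)(C)OCc1coc(C[C@@](C)(O)CC=C)c1I | intermediate
15 | (S)-citramalic acid, (2S)-2-hydroxy-2-methylbutanedioic acid | OC(=O)[C@@](C)(O)CC(=O)O | starting material
16 | 2-[(4S)-2,2,4-trimethyl-5-oxo-1,3-dioxolan-4-yl]acetic acid | CC1(C)OC(=O)[C@](C)(CC(=O)O)O1 | intermediate
17 | N-methoxy-N-methyl-2-[(4S)-2,2,4-trimethyl-5-oxo-1,3-dioxolan-4-yl]acetamide | CON(C)C(=O)C[C@]1(C)OC(C)(C)OC1=O | intermediate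
18 | (2S)-2-hydroxy-4-[methoxy(methyl)amino]-2-methyl-4-oxobutanoic acid | OC(=O)[C@@](C)(O)CC(=O)N(C)OC | intermediate
19 | triethylsilyl (2S)-4-[methoxy(methyl)amino]-2-methyl-4-oxo-2-(triethylsilyloxy)butanoate | CC[Si](CC)(CC)OC(=O)[C@@](C)(O[Si](CC)(CC)CC)CC(=O)N(C)OC | intermediate (not isolated)
20 | (2S)-4-[methoxy(methyl)amino]-2-methyl-4-oxo-2-(triethylsilyloxy)butanoic acid | OC(=O)[C@@](C)(O[Si](CC)(CC)CC)CC(=O)N(C)OC | intermediate
21 | (2S)-4-[methoxy(methyl)amino]-2-methyl-4-oxo-2-(triethylsilyloxy)butanoyl fluoride | FC(=O)[C@@](C)(O[Si](CC)(CC)CC)CC(=O)N(C)OC | intermediate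
22 | potassium alkoxide of 14 | CC(C)(C)[Si](C)(C)OCc1coc(C[C@@](C)(O[K])CC=C)c1I | intermediate (not isolated)
23 | (2S)-1-{4-[(tert-butyldimethylsilyloxy)methyl]-3-iodofuran-2-yl}-2-methylpent-4-en-2-yl (2S)-4-[methoxy(methyl)amino]-2-methyl-4-oxo-2-(triethylsilyloxy)butanoate | C=CC[C@@](C)(Cc1occ(CO[Si](C)(C)C(C)(C)C)c1I)OC(=O)[C@@](C)(O[Si](CC)(CC)CC)CC(=O)N(C)OC | intermediate
24 | (2S)-1-{4-[(tert-butyldimethylsilyloxy)methyl]-3-iodofuran-2-yl}-2-methylpent-4-en-2-yl (2S)-2-methyl-4-oxo-2-(triethylsilyloxy)butanoate | C=CC[C@@](C)(Cc1occ(CO[Si](C)(C)C(C)(C)C)c1I)OC(=O)[C@@](C)(O[Si](CC)(CC)CC)CC=O | intermediate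
25 | arylchromium dichloride from 24 (CrCl2 on C7) | C=CC[C@@](C)(Cc1occ(CO[Si](C)(C)C(C)(C)C)c1[Cr](Cl)Cl)OC(=O)[C@@](C)(O[Si](CC)(CC)CC)CC=O | intermediate (not isolated)
26 | (4S,10S)-13-(tert-butyldimethylsilyloxy)-8,12-epoxy-6-hydroxy-4-(triethylsilyloxy)-2,3-secogermacra-1,7,11-trien-3,10-olide, C6 epimers (furan-fused nine-membered lactone with allyl on C10) | CC(C)(C)[Si](C)(C)OCc1c2c(C[C@](C)(CC=C)OC(=O)[C@@](C)(O[Si](CC)(CC)CC)CC2O)oc1 | intermediate
27 | (4S,10S)-13-(tert-butyldimethylsilyloxy)-8,12-epoxy-6-oxo-4-(triethylsilyloxy)-2,3-secogermacra-1,7,11-trien-3,10-olide | CC(C)(C)[Si](C)(C)OCc1c2c(C[C@](C)(CC=C)OC(=O)[C@@](C)(O[Si](CC)(CC)CC)CC2=O)oc1 | intermediate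
28 | (4S,6S,10S)-13-(tert-butyldimethylsilyloxy)-8,12-epoxy-6-hydroxy-4-(triethylsilyloxy)-2,3-secogermacra-1,7,11-trien-3,10-olide | CC(C)(C)[Si](C)(C)OCc1c2c(C[C@](C)(CC=C)OC(=O)[C@@](C)(O[Si](CC)(CC)CC)C[C@@H]2O)oc1 | intermediate
29 | (4S,6S,10S)-6,13-bis(tert-butyldimethylsilyloxy)-8,12-epoxy-4-(triethylsilyloxy)-2,3-secogermacra-1,7,11-trien-3,10-olide (key-step precursor) | CC(C)(C)[Si](C)(C)OCc1c2c(C[C@](C)(CC=C)OC(=O)[C@@](C)(O[Si](CC)(CC)CC)C[C@@H]2O[Si](C)(C)C(C)(C)C)oc1 | intermediate
30 | titanium alkylidene at C2 of 29 (ligands on titanium not drawn) | CC(C)(C)[Si](C)(C)OCc1c2c(C[C@](C)(CC=[Ti])OC(=O)[C@@](C)(O[Si](CC)(CC)CC)C[C@@H]2O[Si](C)(C)C(C)(C)C)oc1 | intermediate (not isolated)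
31 | oxatitanacyclobutane Ti–C2–C3–O from 30 (ligands on titanium not drawn) | CC(C)(C)[Si](C)(C)OCc1c2c(C[C@]3(C)CC4[Ti]OC4(O3)[C@@](C)(O[Si](CC)(CC)CC)C[C@@H]2O[Si](C)(C)C(C)(C)C)oc1 | intermediate (not isolated)
32 | (4S,6S,10S)-6,13-bis(tert-butyldimethylsilyloxy)-3,10:8,12-diepoxy-4-(triethylsilyloxy)germacra-2,7,11-triene (key-step product) | CC(C)(C)[Si](C)(C)OCc1c2c(C[C@]3(C)CC=C(O3)[C@@](C)(O[Si](CC)(CC)CC)C[C@@H]2O[Si](C)(C)C(C)(C)C)oc1 | intermediate
33 | 8,12-endoperoxide of 32 (peroxide bridge C8–O–O–C12 over the furan) | CC(C)(C)[Si](C)(C)OCC1=C2C3(C[C@]4(C)CC=C(O4)[C@@](C)(O[Si](CC)(CC)CC)C[C@@H]2O[Si](C)(C)C(C)(C)C)OOC1O3 | intermediate (not isolated)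
34 | (4S,6S,10S)-6,13-bis(tert-butyldimethylsilyloxy)-3,10-epoxy-8-hydroxy-4-(triethylsilyloxy)germacra-2,7(11)-dien-12,8-olide, C8 epimers | CC(C)(C)[Si](C)(C)OCC1=C2C(O)(C[C@]3(C)CC=C(O3)[C@@](C)(O[Si](CC)(CC)CC)C[C@@H]2O[Si](C)(C)C(C)(C)C)OC1=O | intermediate
35 | 8-O-methanesulfonyl derivative of 34 | CC(C)(C)[Si](C)(C)OCC1=C2C(OS(C)(=O)=O)(C[C@]3(C)CC=C(O3)[C@@](C)(O[Si](CC)(CC)CC)C[C@@H]2O[Si](C)(C)C(C)(C)C)OC1=O | intermediate (not isolated)
36 | (4S,6S,8E,10S)-6,13-bis(tert-butyldimethylsilyloxy)-3,10-epoxy-4-(triethylsilyloxy)germacra-2,7(11),8-trien-12,8-olide | CC(C)(C)[Si](C)(C)OCC1=C2/C(=C\[C@]3(C)CC=C(O3)[C@@](C)(O[Si](CC)(CC)CC)C[C@@H]2O[Si](C)(C)C(C)(C)C)OC1=O | intermediate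
37 | (4S,6S,8E,10S)-3,10-epoxy-4,6,13-trihydroxygermacra-2,7(11),8-trien-12,8-olide | OCC1=C2/C(=C\[C@]3(C)CC=C(O3)[C@@](C)(O)C[C@@H]2O)OC1=O | intermediate
38 | (4S,6S,8E,10S)-6,13-diacetoxy-3,10-epoxy-4-hydroxygermacra-2,7(11),8-trien-12,8-olide (CNP0144020.1) | CC(=O)OCC1=C2/C(=C\[C@]3(C)CC=C(O3)[C@@](C)(O)C[C@@H]2OC(C)=O)OC1=O | target

## Step count and least certain steps

Total: 22 steps. Longest linear sequence: 16 steps (steps 1, 2, 4–6, 12–22 from 1; equally steps 7–22 from 15).

Step 18 (key step). The alkylidene may transfer to the carbonyl without prior exchange at the alkene, so that only an acyclic ethylidene enol ether forms and no ring closes. The [2+2] addition may also fail because C3 is shielded by C4 and C10, or the Lewis-acidic medium may ionise the furylic C6–O bond or strip the primary silyl ether. The fallback uses known chemistry and sets out from 29. Methylenation of the lactone carbonyl with Cp2TiMe2 in toluene at 80 °C would give the exocyclic enol ether, the 3-methylene derivative of 29, F1. Ring-closing metathesis between this enol ether and the allyl group with the second-generation Grubbs catalyst, RuCl2(=CHPh)(H2IMes)(PCy3), in toluene at 80 °C (ethene is lost) returns to the route at 32.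

Step 12. Acylation may be slow at the doubly hindered centre, leaving the alkoxide time to act as a base at C5 and start β-elimination of silanolate, or to attack the Weinreb amide. The fallback sets out from 14 and 17. Alkoxide 22 would open the dioxolanone 17 at its ring carbonyl, which is tied back and less shielded and expels acetone, to give the C4-hydroxy ester F2. Silylation with TESOTf and 2,6-lutidine returns to the route at 23. This also saves steps 9–11, but oligomerisation through the liberated C4 alkoxide is its own risk.

Step 14. Oxidative addition at the doubly flanked C–I bond may be slow, leading to protodeiodination. The strain of the nine-membered transition state may also favour intermolecular coupling, and the arylnickel intermediate may carbometalate the allyl group. The fallback sets out from 12. The lithiation of step 6 is quenched with Me3SnCl instead of iodine to give the furylstannane carbinol F3. Acylation with 21 as in step 12 gives the stannyl ester F4, and iBu2AlH reduction gives the stannyl aldehyde F5. The ring is then closed by [Rh(cod)(MeCN)2]BF4-catalysed 1,2-addition of the arylstannane to the aldehyde (THF, 60 °C, high dilution), an aryl transfer that also ignores esters. This returns to the route at 26.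

Step 16. The conformation of the nine-membered ring may shield one carbonyl face and override the catalyst, giving poor or reversed facial selectivity. The fallback sets out from 27. Reduction under substrate control (NaBH4, CeCl3, MeOH, −40 °C) is followed, if the undesired (6R)-alcohol F6 predominates, by Mitsunobu inversion (4-nitrobenzoic acid, PPh3, DIAD) to the (6S) 4-nitrobenzoate F7. Methanolysis (K2CO3, MeOH) returns to the route at 28. If the substrate-controlled reduction gives the (6S) alcohol directly, it is 28.

Step 19. Singlet oxygen may also oxidise the enol ether C2=C3 (ene reaction at C1–H or dioxetane formation and cleavage), and the product may be over-oxidised. The fallback sets out from 32. The enol ether is masked by adding methanol (PPTS cat., MeOH, 0 °C) to give the mixed methyl ketal F8. Photooxygenation with iPr2NEt as in step 19 gives the hydroxybutenolide ketal F9, and dehydration as in step 20 gives the ylidene butenolide ketal F10. Elimination of methanol with TMSOTf and iPr2NEt can only go towards C2, because C4 has no hydrogen, and returns to the route at 36.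

## Further compounds

F1 | step 18 | (4S,6S,10S)-6,13-bis(tert-butyldimethylsilyloxy)-8,12-epoxy-3-methylene-4-(triethylsilyloxy)-2,3-secogermacra-1,7,11-triene 3,10-oxide (exocyclic enol ether of 29) | CC(C)(C)[Si](C)(C)OCc1c2c(C[C@](C)(CC=C)OC(=C)[C@@](C)(O[Si](CC)(CC)CC)C[C@@H]2O[Si](C)(C)C(C)(C)C)oc1
F2 | step 12 | (2S)-1-{4-[(tert-butyldimethylsilyloxy)methyl]-3-iodofuran-2-yl}-2-methylpent-4-en-2-yl (2S)-2-hydroxy-4-[methoxy(methyl)amino]-2-methyl-4-oxobutanoate | C=CC[C@@](C)(Cc1occ(CO[Si](C)(C)C(C)(C)C)c1I)OC(=O)[C@@](C)(O)CC(=O)N(C)OC
F3 | step 14 | (2S)-1-{4-[(tert-butyldimethylsilyloxy)methyl]-3-(trimethylstannyl)furan-2-yl}-2-methylpent-4-en-2-ol | CC(C)(C)[Si](C)(C)OCc1coc(C[C@@](C)(O)CC=C)c1[Sn](C)(C)C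
F4 | step 14 | (2S)-1-{4-[(tert-butyldimethylsilyloxy)methyl]-3-(trimethylstannyl)furan-2-yl}-2-methylpent-4-en-2-yl (2S)-4-[methoxy(methyl)amino]-2-methyl-4-oxo-2-(triethylsilyloxy)butanoate | C=CC[C@@](C)(Cc1occ(CO[Si](C)(C)C(C)(C)C)c1[Sn](C)(C)C)OC(=O)[C@@](C)(O[Si](CC)(CC)CC)CC(=O)N(C)OC
F5 | step 14 | (2S)-1-{4-[(tert-butyldimethylsilyloxy)methyl]-3-(trimethylstannyl)furan-2-yl}-2-methylpent-4-en-2-yl (2S)-2-methyl-4-oxo-2-(triethylsilyloxy)butanoate | C=CC[C@@](C)(Cc1occ(CO[Si](C)(C)C(C)(C)C)c1[Sn](C)(C)C)OC(=O)[C@@](C)(O[Si](CC)(CC)CC)CC=O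
F6 | step 16 | (4S,6R,10S)-13-(tert-butyldimethylsilyloxy)-8,12-epoxy-6-hydroxy-4-(triethylsilyloxy)-2,3-secogermacra-1,7,11-trien-3,10-olide | CC(C)(C)[Si](C)(C)OCc1c2c(C[C@](C)(CC=C)OC(=O)[C@@](C)(O[Si](CC)(CC)CC)C[C@H]2O)oc1
F7 | step 16 | (4S,6S,10S)-13-(tert-butyldimethylsilyloxy)-8,12-epoxy-6-(4-nitrobenzoyloxy)-4-(triethylsilyloxy)-2,3-secogermacra-1,7,11-trien-3,10-olide | CC(C)(C)[Si](C)(C)OCc1c2c(C[C@](C)(CC=C)OC(=O)[C@@](C)(O[Si](CC)(CC)CC)C[C@@H]2OC(=O)c3ccc(cc3)[N+](=O)[O-])oc1
F8 | step 19 | (4S,6S,10S)-6,13-bis(tert-butyldimethylsilyloxy)-3,10:8,12-diepoxy-3-methoxy-4-(triethylsilyloxy)germacra-7,11-diene (C3 methyl ketal of 32) | CC(C)(C)[Si](C)(C)OCc1c2c(C[C@]3(C)CCC(OC)(O3)[C@@](C)(O[Si](CC)(CC)CC)C[C@@H]2O[Si](C)(C)C(C)(C)C)oc1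
F9 | step 19 | (4S,6S,10S)-6,13-bis(tert-butyldimethylsilyloxy)-3,10-epoxy-8-hydroxy-3-methoxy-4-(triethylsilyloxy)germacr-7(11)-en-12,8-olide | CC(C)(C)[Si](C)(C)OCC1=C2C(O)(C[C@]3(C)CCC(OC)(O3)[C@@](C)(O[Si](CC)(CC)CC)C[C@@H]2O[Si](C)(C)C(C)(C)C)OC1=O
F10 | step 19 | (4S,6S,8E,10S)-6,13-bis(tert-butyldimethylsilyloxy)-3,10-epoxy-3-methoxy-4-(triethylsilyloxy)germacra-7(11),8-dien-12,8-olide | CC(C)(C)[Si](C)(C)OCC1=C2/C(=C\[C@]3(C)CCC(OC)(O3)[C@@](C)(O[Si](CC)(CC)CC)C[C@@H]2O[Si](C)(C)C(C)(C)C)OC1=O
A1 | alternative 1 | isoxazoline-bridged macrocycle (isoxazoline C6=N–O–C4 across the ten-membered ring) | CC(=O)OCC1=C2/C(=C\[C@]3(C)CC=C(O3)[C@]4(C)CC2=NO4)OC1=O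
A2 | alternative 1 | aldoxime precursor (C6 aldoxime on the butenolide, isopropenyl group on C3 of the dihydrofuran) | CC(=O)OCC1=C(C=NO)/C(=C\[C@]2(C)CC=C(O2)C(C)=C)OC1=O
A3 | alternative 2 | tricyclic oxanorbornene adduct, written with the (6S) silyl ether | C[C@@]12C=C[C@]3(O1)[C@@](C)(O[Si](CC)(CC)CC)C[C@H](O[Si](C)(C)C(C)(C)C)C(=O)[C@@]3(OC(C)=O)C2
A4 | alternative 2 | 2-methyl-5-alkylfuran with tethered 2-acetoxy enone | Cc1ccc(o1)[C@@](C)(O[Si](CC)(CC)CC)C[C@H](O[Si](C)(C)C(C)(C)C)C(=O)C(=C)OC(C)=O
A5 | alternative 3 | ten-membered 3-keto ylidene butenolide with C10 silyl ether | CC(C)(C)[Si](C)(C)OCC1=C2/C(=C\[C@](O[Si](C)(C)C(C)(C)C)(C)CCC(=O)[C@@](C)(OCOC)C[C@@H]2O[Si](C)(C)C(C)(C)C)OC1=O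
A6 | alternative 3 | cis-1,2-dialkenylcyclohexanol fused to the butenolide (C3 vinyl carbinol, C8 (E)-2-silyloxypropenyl) | C=C[C@]1(O)[C@@](C)(OCOC)C[C@H](O[Si](C)(C)C(C)(C)C)C2=C(CO[Si](C)(C)C(C)(C)C)C(=O)O[C@@]12/C=C(\C)O[Si](C)(C)C(C)(C)C
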